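Ring B is disconnected at the C6=C7 enone bond (eremophilane numbering). The cross-conjugated dienone C6=C7–C8(=O)–C9=C10 is an aldol-condensation retron: C6 hangs on the non-enolisable quaternary C5, and C7 is the only enolisable α-carbon of the C8 ketone. One flask turns a ring A carbinol into ring B: Meyer–Schuster rearrangement of a C10 tertiary propargylic alcohol makes the C9=C10–C8=O enone, acid unmasks the C6 aldehyde from its dimethyl acetal, and the C7 enol closes the six-membered ring with loss of water. The precursor is a fully substituted cyclohexane (C3 acetate, cis C4/C5 methyls) carrying the alkyne C9≡C8–C7H2–C11, with C11 held in a lactate-derived dioxolanone.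

Key step: step 7

Remark: atoms are numbered as in eremophilane (ring A = C1–C5 and C10; ring B = C5–C10; C11 bears the C12 carboxyl and the C13 methyl); compounds 1, 7 and 15 are taken as purchasable.

Step 1
Reactants: 1 2,3-dimethylcyclohex-2-en-1-one
Product: 2 (S)-2,3-dimethylcyclohex-2-en-1-ol
Conditions: (R)-2-methyl-CBS-oxazaborolidine (10 mol%), BH3·SMe2, THF, −20 °C; MeOH quench
Reagents that add atoms: none
Why: Corey–Bakshi–Shibata reduction, in which the α-methylated alkenyl arm of the ketone acts as the large group, so hydride should be delivered to the face that gives the (S)-carbinol, the future C3.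

Step 2
Reactants: 2 (S)-2,3-dimethylcyclohex-2-en-1-ol
Product: 3 (S)-2,3-dimethylcyclohex-2-en-1-yl acetate
Conditions: Ac2O, pyridine, DMAP (5 mol%), CH2Cl2, 0 °C to rt
Reagents that add atoms: acetic anhydride CC(=O)OC(C)=O
Why: DMAP-catalysed O-acylation with retention installs the C3 acetate of the target early, where it also deactivates the C3–H bond towards the next oxidation.

Step 3
Reactants: 3 (S)-2,3-dimethylcyclohex-2-en-1-yl acetate
Product: 4 (S)-2,3-dimethyl-4-oxocyclohex-2-en-1-yl acetate
Conditions: Rh2(cap)4 (dirhodium tetracaprolactamate, 1 mol%), t-BuOOH (70% aq., 5 equiv), NaHCO3, CH2Cl2, rt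
Reagents that add atoms: tert-butyl hydroperoxide CC(C)(C)OO
Why: Doyle-type radical allylic oxidation should take place at the only ring allylic methylene (future C10), because the acetoxy-bearing C3–H is electronically deactivated, and the C3 stereocentre is not touched.

Step 4
Reactants: 4 (S)-2,3-dimethyl-4-oxocyclohex-2-en-1-yl acetate
Product: 6 (1S,2R,3S)-3-(dimethoxymethyl)-2,3-dimethyl-4-oxocyclohexyl acetate, via triethylsilyl enol ether 5 (not isolated)
Conditions: RhCl(PPh3)3 (2 mol%), Et3SiH (1.5 equiv), benzene, 60 °C; evaporate; then HC(OMe)3 (3 equiv), TMSOTf (10 mol%), CH2Cl2, −78 to −40 °C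
Reagents that add atoms: trimethyl orthoformate COC(OC)OC
Why: Ojima 1,4-hydrosilylation should deliver hydride to C4 anti to the C3 acetate (C4 methyl cis to the acetate), and the regiodefined enol silane 5 should then undergo a Mukaiyama-type alkylation by the dimethoxycarbenium ion on the face opposite the C4 methyl and C3 acetate, which sets quaternary C5 with its methyl cis to the C4 methyl.

Step 5
Reactants: 7 (2S,5S)-2-tert-butyl-5-methyl-1,3-dioxolan-4-one
Product: 8 (2S,5R)-2-tert-butyl-5-methyl-5-(prop-2-yn-1-yl)-1,3-dioxolan-4-one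
Conditions: LDA (1.1 equiv), THF, −78 °C; propargyl bromide (1.5 equiv), −78 to −30 °C
Reagents that add atoms: propargyl bromide C#CCBr
Why: Seebach self-regeneration of stereocentres: the lithium enolate should be alkylated (SN2) anti to the tert-butyl group, so the propargyl group replaces the lactate hydrogen with retention and fixes the (R)-configured quaternary carbon that becomes C11.

Step 6
Reactants: 8 (2S,5R)-2-tert-butyl-5-methyl-5-(prop-2-yn-1-yl)-1,3-dioxolan-4-one, 6 (1S,2R,3S)-3-(dimethoxymethyl)-2,3-dimethyl-4-oxocyclohexyl acetate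
Product: 9 (1S,2R,3R)-4-{3-[(2S,4R)-2-tert-butyl-4-methyl-5-oxo-1,3-dioxolan-4-yl]prop-1-yn-1-yl}-3-(dimethoxymethyl)-4-hydroxy-2,3-dimethylcyclohexyl acetate (both carbinol epimers)
Conditions: 8 (1.3 equiv), LDA (1.25 equiv), THF, −78 °C; CeCl3 (1.5 equiv), −78 °C; then 6, −78 to −40 °C; aq. NH4Cl
Reagents that add atoms: none
Why: 1,2-addition of the alkynylcerium reagent (Imamoto conditions) to the hindered, enolisable C10 ketone forms the C9–C10 bond while the weakly basic reagent should spare the acetate and the acylal, and the carbinol configuration is irrelevant because C10 becomes sp2 in step 7.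

Step 7
Reactants: 9 (1S,2R,3R)-4-{3-[(2S,4R)-2-tert-butyl-4-methyl-5-oxo-1,3-dioxolan-4-yl]prop-1-yn-1-yl}-3-(dimethoxymethyl)-4-hydroxy-2,3-dimethylcyclohexyl acetate
Product: 13 (1R,2S,8aR)-7-[(2S,4R)-2-tert-butyl-4-methyl-5-oxo-1,3-dioxolan-4-yl]-1,8a-dimethyl-6-oxo-1,2,3,4,6,8a-hexahydronaphthalen-2-yl acetate, via E-enone dimethyl acetal 10 (not isolated), via Z-enone aldehyde 11 (not isolated), via ring B aldol adduct 12 (not isolated)
Conditions: Bu4NReO4 (10 mol%), TsOH·H2O (30 mol%), ClCH2CH2Cl, rt; then H2O (2 equiv), 70 °C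
Reagents that add atoms: none
Why: The perrhenate ester of the C10 carbinol should undergo a [3,3] shift to the allenyl perrhenate and collapse to enone 10 (Meyer–Schuster rearrangement); the acid then unmasks the C6 aldehyde, equilibrates the E and Z enones through the C1 dienol, and lets the C8 enol attack C6 through C7, after which aldol 12 loses water. The closest known reaction type is a Meyer–Schuster rearrangement followed by an acid-catalysed intramolecular aldol condensation of the Robinson type. Ring B closes in the 6-(enolendo)-exo-trig mode. The C6 and C7 stereocentres of 12 are erased by dehydration, so no permanent stereocentre is formed, and C3, C4, C5 and C11 cannot epimerise (C5 and C11 are quaternary, C4 is not α to a carbonyl). The step needs regioselective enolisation and the Z geometry at C9=C10: C7 is the only α-CH2 of the C8 ketone and the C6 aldehyde has no α-hydrogen, while only the Z isomer can cyclise and irreversible dehydration drains the E/Z equilibrium. Loss of the C11 oxygen by β-elimination is held back because that oxygen is tied into the dioxolanone ring and ionisation at C11 would place positive charge next to the C12 carbonyl.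

Step 8
Reactants: 13 (1R,2S,8aR)-7-[(2S,4R)-2-tert-butyl-4-methyl-5-oxo-1,3-dioxolan-4-yl]-1,8a-dimethyl-6-oxo-1,2,3,4,6,8a-hexahydronaphthalen-2-yl acetate
Product: 14 (2R)-2-[(7S,8R,8aR)-7-acetoxy-8,8a-dimethyl-3-oxo-3,5,6,7,8,8a-hexahydronaphthalen-2-yl]-2-hydroxypropanoic acid
Conditions: LiOH (1.5 equiv), THF/H2O (3:1), 0 °C, short reaction time; then 1 M HCl to pH 2
Reagents that add atoms: lithium hydroxide [Li+].[OH-]
Why: Nucleophilic acyl substitution at the acylal carbonyl, which is far more electrophilic than the hindered axial C3 acetate, should open the dioxolanone, and the hemiacetal alkoxide collapses to pivalaldehyde and the free tertiary C11 hydroxyl without touching a stereocentre.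

Step 9
Reactants: 15 (R)-2-methylbutanoic acid
Product: 16 (R)-2-methylbutanoyl chloride
Conditions: (COCl)2 (1.2 equiv), DMF (cat.), CH2Cl2, 0 °C to rt; used as a solution
Reagents that add atoms: oxalyl chloride ClC(=O)C(Cl)=O
Why: Vilsmeier-type activation with oxalyl chloride and catalytic DMF converts the acid into the acyl chloride under base-free conditions that should not enolise the α-stereocentre.

Step 10
Reactants: 14 (2R)-2-[(7S,8R,8aR)-7-acetoxy-8,8a-dimethyl-3-oxo-3,5,6,7,8,8a-hexahydronaphthalen-2-yl]-2-hydroxypropanoic acid, 16 (R)-2-methylbutanoyl chloride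
Product: 17 (2R)-2-[(7S,8R,8aR)-7-acetoxy-8,8a-dimethyl-3-oxo-3,5,6,7,8,8a-hexahydronaphthalen-2-yl]-2-{[(2R)-2-methylbutanoyl]oxy}propanoic acid
Conditions: 16 (3 equiv), pyridine (6 equiv), CH2Cl2, 0 °C to rt; then THF/aq. NaHCO3, then acidify to pH 2
Reagents that add atoms: none
Why: O-acylation of the tertiary α-hydroxy acid by the acyl chloride, assisted by the neighbouring carboxyl through its mixed anhydride (O-to-O acyl transfer through a five-membered transition state), should give the C11 ester with both stereocentres unchanged, and the bicarbonate work-up hydrolyses residual mixed anhydride to the free C12 acid.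

Compound list

1 | 2,3-dimethylcyclohex-2-en-1-one | CC1=C(C)C(=O)CCC1 | starting material
2 | (S)-2,3-dimethylcyclohex-2-en-1-ol | O[C@H]1CCCC(C)=C1C | intermediate
3 | (S)-2,3-dimethylcyclohex-2-en-1-yl acetate | CC(=O)O[C@H]1CCCC(C)=C1C | intermediate
4 | (S)-2,3-dimethyl-4-oxocyclohex-2-en-1-yl acetate | O=C1CC[C@H](OC(C)=O)C(C)=C1C | intermediate
5 | (1S,2R)-2,3-dimethyl-4-(triethylsilyloxy)cyclohex-3-en-1-yl acetate | CC1=C(O[Si](CC)(CC)CC)CC[C@H](OC(C)=O)[C@@H]1C | intermediate
6 | (1S,2R,3S)-3-(dimethoxymethyl)-2,3-dimethyl-4-oxocyclohexyl acetate | COC(OC)[C@]1(C)[C@@H](C)[C@@H](OC(C)=O)CCC1=O | intermediate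
7 | (2S,5S)-2-tert-butyl-5-methyl-1,3-dioxolan-4-one | C[C@@H]1O[C@H](C(C)(C)C)OC1=O | starting material
8 | (2S,5R)-2-tert-butyl-5-methyl-5-(prop-2-yn-1-yl)-1,3-dioxolan-4-one | C#CC[C@@]1(C)O[C@H](C(C)(C)C)OC1=O | intermediate
9 | (1S,2R,3R)-4-{3-[(2S,4R)-2-tert-butyl-4-methyl-5-oxo-1,3-dioxolan-4-yl]prop-1-yn-1-yl}-3-(dimethoxymethyl)-4-hydroxy-2,3-dimethylcyclohexyl acetate (carbinol epimers) | COC(OC)[C@]1(C)[C@@H](C)[C@@H](OC(C)=O)CCC1(O)C#CC[C@@]2(C)O[C@H](C(C)(C)C)OC2=O | intermediate
10 | (1S,2R,3R,4E)-4-{3-[(2S,4R)-2-tert-butyl-4-methyl-5-oxo-1,3-dioxolan-4-yl]-2-oxopropylidene}-3-(dimethoxymethyl)-2,3-dimethylcyclohexyl acetate | COC(OC)[C@]1(C)[C@@H](C)[C@@H](OC(C)=O)CC/C1=C\C(=O)C[C@@]2(C)O[C@H](C(C)(C)C)OC2=O | intermediate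
11 | (1S,2R,3R,4Z)-4-{3-[(2S,4R)-2-tert-butyl-4-methyl-5-oxo-1,3-dioxolan-4-yl]-2-oxopropylidene}-3-formyl-2,3-dimethylcyclohexyl acetate | O=C[C@]1(C)[C@@H](C)[C@@H](OC(C)=O)CC/C1=C/C(=O)C[C@@]2(C)O[C@H](C(C)(C)C)OC2=O | intermediate
12 | (1R,2S,8aR)-7-[(2S,4R)-2-tert-butyl-4-methyl-5-oxo-1,3-dioxolan-4-yl]-8-hydroxy-1,8a-dimethyl-6-oxo-1,2,3,4,6,7,8,8a-octahydronaphthalen-2-yl acetate (epimers at the two new carbons) | CC(C)(C)[C@H]1O[C@@](C)(C(=O)O1)C2C(O)[C@@]3(C)C(=CC2=O)CC[C@H](OC(C)=O)[C@@H]3C | intermediate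
13 | (1R,2S,8aR)-7-[(2S,4R)-2-tert-butyl-4-methyl-5-oxo-1,3-dioxolan-4-yl]-1,8a-dimethyl-6-oxo-1,2,3,4,6,8a-hexahydronaphthalen-2-yl acetate | CC(C)(C)[C@H]1O[C@@](C)(C(=O)O1)C2=C[C@@]3(C)C(=CC2=O)CC[C@H](OC(C)=O)[C@@H]3C | intermediate
14 | (2R)-2-[(7S,8R,8aR)-7-acetoxy-8,8a-dimethyl-3-oxo-3,5,6,7,8,8a-hexahydronaphthalen-2-yl]-2-hydroxypropanoic acid | O[C@@](C)(C(=O)O)C1=C[C@@]2(C)C(=CC1=O)CC[C@H](OC(C)=O)[C@@H]2C | intermediate
15 | (R)-2-methylbutanoic acid | CC[C@@H](C)C(=O)O | starting material
16 | (R)-2-methylbutanoyl chloride | CC[C@@H](C)C(=O)Cl | intermediate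
17 | (2R)-2-[(7S,8R,8aR)-7-acetoxy-8,8a-dimethyl-3-oxo-3,5,6,7,8,8a-hexahydronaphthalen-2-yl]-2-{[(2R)-2-methylbutanoyl]oxy}propanoic acid | CC[C@@H](C)C(=O)O[C@@](C)(C(=O)O)C1=C[C@@]2(C)C(=CC1=O)CC[C@H](OC(C)=O)[C@@H]2C | target

Total step count: 10. Longest linear sequence: 8 steps (steps 1, 2, 3, 4, 6, 7, 8, 10).

Steps most likely to fail

Step 7. The E-enone may equilibrate to the Z isomer too slowly, so that acid-induced loss of the C11 oxygen through the C8 enol, or cleavage of the acylal, overtakes ring closure. The fallback removes the geometric constraint and sets out from 9. Gold-catalysed Meyer–Schuster rearrangement (Ph3PAuNTf2, MeOH, toluene, rt) would give enone 10, now isolated. Hydrogenation of its C9=C10 bond (H2, Pd/C, EtOAc) would give the saturated keto acetal F1. Acid-mediated acetal cleavage and aldol condensation (TsOH·H2O, toluene, 80 °C) on the freely rotating chain would give the ring B cyclohexenone F2. Dehydrogenation across C9–C10 (DDQ, dioxane, 100 °C) would then return to the route at 13.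

Step 4. The tetrasubstituted enone may undergo 1,4-hydrosilylation sluggishly, or hydride may be delivered with poor facial selectivity or in the 1,2 sense. The fallback sets out from 4. Heterogeneous hydrogenation (H2, Rh/Al2O3, EtOAc) from the face anti to the acetate would give the saturated ketone F3. Thermodynamic enol silylation (TMSCl, NaI, Et3N, MeCN) would give the tetrasubstituted trimethylsilyl enol ether F4. The same orthoformate alkylation (HC(OMe)3, TMSOTf, CH2Cl2, −78 °C) would then return to the route at 6.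

Step 8. Opening of the hindered acylal may be slow enough that the C3 acetate is saponified at the same time. The fallback accepts this and sets out from 13. Excess LiOH (THF/H2O, rt) would give the dihydroxy acid F5. Allylation of the carboxylate (allyl bromide, KHCO3, DMF) would give the allyl ester F6. Acetylation of the secondary hydroxyl only (Ac2O, pyridine, no DMAP) would give the acetate F7. Acylation of the tertiary hydroxyl with 16 (DMAP, pyridine, CH2Cl2) would give the allyl ester F8 of the target. Deallylation (Pd(PPh3)4, morpholine, THF) would then come back to the route at 17.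

Further compounds

F1 | step 7 | compound 10 with the C9=C10 double bond hydrogenated (saturated keto acetal, C10 epimers) | COC(OC)[C@]1(C)[C@@H](C)[C@@H](OC(C)=O)CCC1CC(=O)C[C@@]2(C)O[C@H](C(C)(C)C)OC2=O
F2 | step 7 | 9,10-dihydro analogue of compound 13 (ring B cyclohex-6-en-8-one, C10 epimers) | CC(C)(C)[C@H]1O[C@@](C)(C(=O)O1)C2=C[C@@]3(C)C(CC2=O)CC[C@H](OC(C)=O)[C@@H]3C
F3 | step 4 | (1S,2R)-2,3-dimethyl-4-oxocyclohexyl acetate (epimers at C3 of the ring) | CC1C(=O)CC[C@H](OC(C)=O)[C@@H]1C
F4 | step 4 | (1S,2R)-2,3-dimethyl-4-(trimethylsilyloxy)cyclohex-3-en-1-yl acetate | CC1=C(O[Si](C)(C)C)CC[C@H](OC(C)=O)[C@@H]1C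
F5 | step 8 | (2R)-2-hydroxy-2-[(7S,8R,8aR)-7-hydroxy-8,8a-dimethyl-3-oxo-3,5,6,7,8,8a-hexahydronaphthalen-2-yl]propanoic acid | O[C@@](C)(C(=O)O)C1=C[C@@]2(C)C(=CC1=O)CC[C@H](O)[C@@H]2C
F6 | step 8 | allyl ester of F5 | O[C@@](C)(C(=O)OCC=C)C1=C[C@@]2(C)C(=CC1=O)CC[C@H](O)[C@@H]2C
F7 | step 8 | allyl ester of compound 14 | O[C@@](C)(C(=O)OCC=C)C1=C[C@@]2(C)C(=CC1=O)CC[C@H](OC(C)=O)[C@@H]2C
F8 | step 8 | allyl ester of compound 17 | CC[C@@H](C)C(=O)O[C@@](C)(C(=O)OCC=C)C1=C[C@@]2(C)C(=CC1=O)CC[C@H](OC(C)=O)[C@@H]2C
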